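Substrate, product and catalyst intermediate always add up to the substrate charged. The intermediate can hold no more than the catalyst charged, 0.711% of the substrate in Saturday's and Tuesday's flasks. So substrate lost is nearly product made, and I reckon on substrate.

| flask | substrate | free catalyst | added ligand | temperature | remark | time |
|---|---|---|---|---|---|---|
| spring | 38 mM | 0.14 mM | 1.3 mM | 28 °C | run made earlier |  |
| noon | 38 mM | 0.20 mM | 1.3 mM | 44 °C | run made earlier |  |
| Saturday's | 38 mM | 0.27 mM | 1.3 mM |  | at 50 °C throughout | 5.0 min |
| Tuesday's | 38 mM | 0.27 mM | 1.3 mM |  | at 50 °C until 1.0 min, from then on at 20 °C | 5.0 min |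

| run | time / min | product / % | substrate / % |
|---|---|---|---|
| spring | 1.33 | 2.9 | 96.9 |
| spring | 3.00 | 7.0 | 93.3 |
| spring | 6.00 | 11.4 | 87.5 |
| spring | 15.0 | 29.0 | 71.8 |
| noon | 1.33 | 27.0 | 71.5 |
| noon | 2.50 | 48.8 | 50.4 |
| noon | 4.00 | 68.1 | 29.8 |
| noon | 5.00 | 77.0 | 22.3 |

(readings scatter by 1 percentage point)

- the winner by amount of product, in percent of the substrate charged; "neither" if no more than 2 percentage points parts them (Saturday's / Tuesday's / neither)
- how much product is there at the end, in percent of the substrate charged: Saturday's
- how much product is there at the end, in percent of the substrate charged: Tuesday's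

All four flasks share the substrate and ligand charges, so I compare them by one rough number, reckoned as if the loss of substrate were first order; that is an approximation, and I test it below. I call the specific constant the first-order loss per minute, per mM of catalyst charged. The last spring reading gives 0.158 mM⁻¹ min⁻¹, and the last noon reading gives 1.50 mM⁻¹ min⁻¹. That pair implies an apparent activation energy of 112 kJ mol⁻¹.

Carried up to 50 °C, the specific constant is 3.30 mM⁻¹ min⁻¹; this hot specific constant is what I carry forward. Saturday's flask then reaches 98.8% product. Tuesday's flask reaches 58.9% in its hot stretch. At 20 °C the constant is 0.0466 mM⁻¹ min⁻¹, far smaller than the hot one.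

The weak link is the hot stretch, which is short, while my constant comes from a whole run. So I go round once more. The first noon reading gives 1.26 mM⁻¹ min⁻¹, less than the whole-run value, though it carries the scatter of a reading. Scaling the hot constant by that ratio leaves 47.3% substrate in Tuesday's flask at the change. The cold stretch takes this to 45.0%. I commit to 55.0% product for Tuesday's, so Saturday's gives more.

The forecast also picks Saturday's, with 98.5% (94% to 100%) for Saturday's and 61% (50% to 72%) for Tuesday's, above my figure, and says “Tuesday's run effectively stops when it is chilled”.

The flask gives 50.8% for Tuesday's and 98.8% for Saturday's, so the winner is Saturday's.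

    substrate + free catalyst ⇌ catalyst intermediate (K = 150 M⁻¹, k = 120 M⁻¹ s⁻¹, Ea = 51.0 kJ mol⁻¹, ΔH = −9.00 kJ mol⁻¹)
    catalyst intermediate → free catalyst + product (k = 3.10 s⁻¹, Ea = 74.0 kJ mol⁻¹)
    free catalyst + added ligand ⇌ idle complex, settled at all times (K = 400 M⁻¹, ΔH = −88.0 kJ mol⁻¹)
    (constants at 50 °C)

Saturday's 1.22% of remaining substrate reads back as a specific constant of 3.27 mM⁻¹ min⁻¹, beside my 3.30 mM⁻¹ min⁻¹. Tuesday's flask parts from my reckoning at the change: at 1.00 min it holds 51.8% substrate against my 47.3%. A flask like Saturday's kept at 25 °C takes the hot constant down to 0.101 mM⁻¹ min⁻¹, which leaves 87.3% substrate. That flask ends with 87% substrate and 13.2% product.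

The numbers in the tables stem from a simulated flask from invented constants; scatter was added.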